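**Retrosynthetic overview**
1. The oxolane, the only ring, is closed last through the C5–O bond: the veratryl carbinol adds to a p-quinone methide carrying a 4-hydroxy-3,5-dimethoxyphenyl group, and the phenol is methylated in the same flask.
2. The quinone methide arises by tautomerisation of a 4-hydroxystyrene; C4 and C5 are set there under thermodynamic control.
3. The styrene is cut at the aryl–alkene bond (Heck) into 4-bromo-2,6-dimethoxyphenol and a homoallylic alcohol.
4. The homoallylic alcohol, which carries C2 and C3, is cut at C2–C3: asymmetric allylboration of 3,4-dimethoxybenzaldehyde with a (Z)-2-methylbut-2-enyl boronate.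
5. The boronate comes from (Z)-2-bromobut-2-ene and (chloromethyl)boronic acid pinacol ester.

Assumption: geometrically pure (Z)-2-bromobut-2-ene and 4-bromo-2,6-dimethoxyphenol are bought; ring positions are numbered as in the target (O1, C2 dimethoxyphenyl, C3, C4, C5 trimethoxyphenyl), which is 2,3-cis, 3,4-trans, 4,5-trans.

**Step 1**
Reactants: 1 (Z)-2-bromobut-2-ene; 2 (chloromethyl)boronic acid pinacol ester
Product: 5 (Z)-2-methylbut-2-en-1-ylboronic acid pinacol ester, via alkenyllithium 3 (not isolated), via boronate complex 4 (not isolated)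
Conditions: t-BuLi (2.0 equiv), THF/Et2O, −78 °C; then 2, −78 °C to rt
Reagents that add atoms: none
Why: Bromine–lithium exchange keeps the alkene geometry, and the alkenyl group of complex 4 then migrates from boron to carbon with loss of chloride (Matteson-type 1,2-metallate rearrangement), so CH2B ends cis to the C4 methyl group (the CIP letter of 3 and 4 is E only because of priorities).

**Step 2**
Reactants: 5 (Z)-2-methylbut-2-en-1-ylboronic acid pinacol ester; 6 veratraldehyde (3,4-dimethoxybenzaldehyde)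
Product: 8 (1R,2S)-1-(3,4-dimethoxyphenyl)-2,3-dimethylbut-3-en-1-ol, via borate ester 7 (not isolated)
Conditions: (R)-3,3'-bis(2,4,6-triisopropylphenyl)-1,1'-binaphthyl-2,2'-diyl hydrogen phosphate (5 mol%), 4 Å MS, toluene, −30 °C; then aq. NaHCO3
Reagents that add atoms: none
Why: Chiral phosphoric acid-catalysed allylboration through a closed chair-like six-membered transition state, in which the (Z)-methyl group gives the syn adduct and the (R)-acid, which delivers (R)-carbinols from aryl aldehydes with allyl and crotyl pinacol boronates, fixes the aldehyde face, so C2 (R) and C3 (S) of the target are both set here.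

**Step 3**
Reactants: 8 (1R,2S)-1-(3,4-dimethoxyphenyl)-2,3-dimethylbut-3-en-1-ol; 9 bromophenol 4-bromo-2,6-dimethoxyphenol
Product: 10 styrylphenol 4-[(1E,3S,4R)-4-(3,4-dimethoxyphenyl)-4-hydroxy-2,3-dimethylbut-1-en-1-yl]-2,6-dimethoxyphenol
Conditions: Pd(OAc)2 (5 mol%), P(t-Bu)3·HBF4 (10 mol%), K2CO3 (3 equiv), DMF, 100 °C, Ar
Reagents that add atoms: none
Why: Mizoroki–Heck reaction in which the arylpalladium bromide adds its aryl group to the terminal carbon of the 1,1-disubstituted alkene and beta-hydride elimination toward the new benzylic CH2 gives the conjugated styrene; the two stereocentres are not touched, the alkene geometry does not matter for step 4, and the basic medium keeps the phenoxide from cyclising early.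

**Step 4**
Reactants: 10 styrylphenol 4-[(1E,3S,4R)-4-(3,4-dimethoxyphenyl)-4-hydroxy-2,3-dimethylbut-1-en-1-yl]-2,6-dimethoxyphenol
Product: 13 (2R,3S,4S,5S)-2-(3,4-dimethoxyphenyl)-3,4-dimethyl-5-(3,4,5-trimethoxyphenyl)oxolane, via quinone methide 11 (not isolated), via phenol 12 (not isolated)
Conditions: (PhO)2P(O)OH (10 mol%), toluene (0.02 M), 40 °C, Ar; then K2CO3, MeI, DMF, 40 °C
Reagents that add atoms: iodomethane, CI
Why: Proposed new method: a redox-neutral, stereoconvergent cycloisomerisation in which the bifunctional phosphoric acid tautomerises the 4-hydroxystyrene 10 to p-quinone methide 11 (proton to C4 while the phenolic proton is taken up) and the veratryl carbinol closes the ring by 5-exo oxa-1,6-addition (oxa-Michael type), forming the C5–O bond; ring opening and quinone methide/styrene tautomerism are expected to be reversible only at the phenol-bearing benzylic carbon, so C4 and C5 should equilibrate to the least strained 3,4-trans-4,5-trans isomer while the non-phenolic C2–O bond and the C2/C3 cis pair stay fixed, and Williamson O-methylation in the same flask removes the phenol and locks the result; the closest known reaction type is the phosphoric acid-catalysed addition of nucleophiles to p-quinone methides generated from 4-vinylphenols or 4-hydroxybenzyl alcohols.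

**Compound list**
1 | (Z)-2-bromobut-2-ene | C/C=C(C)\Br | starting material
2 | (chloromethyl)boronic acid pinacol ester, 2-(chloromethyl)-4,4,5,5-tetramethyl-1,3,2-dioxaborolane | ClCB1OC(C)(C)C(C)(C)O1 | starting material
3 | (2E)-but-2-en-2-yllithium (Li cis to the C4 methyl) | C/C=C(C)\[Li] | intermediate
4 | lithium (chloromethyl)[(2E)-but-2-en-2-yl](2,3-dimethylbutane-2,3-diolato)borate | C/C=C(C)\[B-]1(CCl)OC(C)(C)C(C)(C)O1.[Li+] | intermediate
5 | (Z)-2-methylbut-2-en-1-ylboronic acid pinacol ester, 4,4,5,5-tetramethyl-2-[(2Z)-2-methylbut-2-en-1-yl]-1,3,2-dioxaborolane | C/C=C(C)\CB1OC(C)(C)C(C)(C)O1 | intermediate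
6 | veratraldehyde, 3,4-dimethoxybenzaldehyde | COc1ccc(C=O)cc1OC | starting material
7 | borate ester 2-{[(1R,2S)-1-(3,4-dimethoxyphenyl)-2,3-dimethylbut-3-en-1-yl]oxy}-4,4,5,5-tetramethyl-1,3,2-dioxaborolane | COc1ccc([C@H](OB2OC(C)(C)C(C)(C)O2)[C@@H](C)C(C)=C)cc1OC | intermediate
8 | (1R,2S)-1-(3,4-dimethoxyphenyl)-2,3-dimethylbut-3-en-1-ol | COc1ccc([C@H](O)[C@@H](C)C(C)=C)cc1OC | intermediate
9 | 4-bromo-2,6-dimethoxyphenol | COc1cc(Br)cc(OC)c1O | starting material
10 | 4-[(1E,3S,4R)-4-(3,4-dimethoxyphenyl)-4-hydroxy-2,3-dimethylbut-1-en-1-yl]-2,6-dimethoxyphenol | COc1ccc([C@H](O)[C@@H](C)/C(C)=C/c2cc(OC)c(O)c(OC)c2)cc1OC | intermediate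
11 | quinone methide 4-[(3S,4R)-4-(3,4-dimethoxyphenyl)-4-hydroxy-2,3-dimethylbutylidene]-2,6-dimethoxycyclohexa-2,5-dien-1-one (C2 of the chain equilibrating) | COc1ccc([C@H](O)[C@@H](C)C(C)C=C2C=C(OC)C(=O)C(OC)=C2)cc1OC | intermediate
12 | phenol 4-[(2S,3S,4S,5R)-5-(3,4-dimethoxyphenyl)-3,4-dimethyloxolan-2-yl]-2,6-dimethoxyphenol | COc1ccc([C@@H]2O[C@H](c3cc(OC)c(O)c(OC)c3)[C@@H](C)[C@@H]2C)cc1OC | intermediate
13 | (2R,3S,4S,5S)-2-(3,4-dimethoxyphenyl)-3,4-dimethyl-5-(3,4,5-trimethoxyphenyl)oxolane | COc1ccc([C@@H]2O[C@H](c3cc(OC)c(OC)c(OC)c3)[C@@H](C)[C@@H]2C)cc1OC | target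

**Count**
Total steps: 4. Longest linear sequence: 4 (steps 1 to 4; 2, 6 and 9 are bought).

**Steps most likely to fail, with fallbacks**

Step 4 (the proposed new step) is the least certain. The tautomerisation to 11 may be too slow with so weak an acid. A stronger acid could ionise the veratryl C2–O bond (all-trans isomer) or let the veratryl ring attack C5 (aryltetralin). The fallback uses known chemistry only, sets out from 8 and comes back at 13.
- Alcohol 8 is hydroborated with dicyclohexylborane (2.2 equiv, THF, 0 °C to rt) to the bis-boryl adduct dicyclohexyl[(3S,4R)-4-(dicyclohexylboranyloxy)-4-(3,4-dimethoxyphenyl)-2,3-dimethylbutyl]borane F1.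
- NaOH/H2O2 oxidises F1 in the same flask to the diol (1R,2S)-1-(3,4-dimethoxyphenyl)-2,3-dimethylbutane-1,4-diol F2 (both C3 epimers).
- Catalytic TEMPO with PhI(OAc)2 (CH2Cl2) oxidises the primary alcohol and the lactol that follows, and DBU then moves the methyl group next to the carbonyl to the trans position, giving the lactone (3S,4S,5R)-5-(3,4-dimethoxyphenyl)-3,4-dimethyloxolan-2-one F3.
- 3,4,5-Trimethoxyphenyllithium (from 5-bromo-1,2,3-trimethoxybenzene and n-BuLi, THF, −78 °C) adds once to give the hemiketal (3S,4S,5R)-5-(3,4-dimethoxyphenyl)-3,4-dimethyl-2-(3,4,5-trimethoxyphenyl)oxolan-2-ol F4.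
- Et3SiH with BF3·OEt2 (CH2Cl2, −78 °C) reduces the cyclic oxocarbenium ion. By analogy with hemiketal reductions in this lignan class, hydride should enter cis to the neighbouring C4 methyl group, so the aryl group ends trans to it and 13 results.

Step 3 may give alkene isomer mixtures, chain-walking of palladium hydride to the aryl ketone, or slow oxidative addition of the electron-rich bromophenol. The fallback sets out from 8 and comes back at 12.
- Alcohol 8 is hydroborated with 9-BBN (2.2 equiv, THF, 60 °C) to the bis-boryl adduct 9-[(3S,4R)-4-(9-borabicyclo[3.3.1]nonan-9-yloxy)-4-(3,4-dimethoxyphenyl)-2,3-dimethylbutyl]-9-borabicyclo[3.3.1]nonane F5.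
- F5 is coupled in the same flask with 9 (PdCl2(dppf), K3PO4, DMF/H2O, 60 °C; B-alkyl Suzuki–Miyaura coupling) to the saturated phenol 4-[(3S,4R)-4-(3,4-dimethoxyphenyl)-4-hydroxy-2,3-dimethylbutyl]-2,6-dimethoxyphenol F6 (both C2 epimers of the chain).
- Ag2O (1.1 equiv, CH2Cl2, rt) oxidises the 4-alkylphenol to quinone methide 11, which closes at once to 12.
- The acid of step 4 then levels the mixture at C4 before methylation, so this fallback still depends on the equilibration proposed in step 4.

Step 2 may be slow or less selective with the trisubstituted allylboronate, which has not been used with this catalyst. The fallback sets out from 6 and comes back at 8.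
- Aldehyde 6 is added to the titanium enolate of (R)-4-benzyl-3-propanoyl-1,3-oxazolidin-2-one (TiCl4, i-Pr2NEt, N-methylpyrrolidone, CH2Cl2, 0 °C; auxiliary-controlled syn-aldol) to give the aldol adduct (4R)-4-benzyl-3-[(2R,3R)-3-(3,4-dimethoxyphenyl)-3-hydroxy-2-methylpropanoyl]-1,3-oxazolidin-2-one F7.
- MeNH(OMe)·HCl with AlMe3 (CH2Cl2) gives the Weinreb amide (2R,3R)-3-(3,4-dimethoxyphenyl)-3-hydroxy-N-methoxy-N,2-dimethylpropanamide F8.
- MeMgBr (THF, 0 °C) gives the ketone (3R,4R)-4-(3,4-dimethoxyphenyl)-4-hydroxy-3-methylbutan-2-one F9.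
- Methylenation with Ph3P=CH2 (THF, 0 °C) returns 8.

**Further compounds**
F1 | step 4 | dicyclohexyl[(3S,4R)-4-(dicyclohexylboranyloxy)-4-(3,4-dimethoxyphenyl)-2,3-dimethylbutyl]borane | COc1ccc([C@H](OB(C2CCCCC2)C2CCCCC2)[C@@H](C)C(C)CB(C2CCCCC2)C2CCCCC2)cc1OC
F2 | step 4 | (1R,2S)-1-(3,4-dimethoxyphenyl)-2,3-dimethylbutane-1,4-diol | COc1ccc([C@H](O)[C@@H](C)C(C)CO)cc1OC
F3 | step 4 | (3S,4S,5R)-5-(3,4-dimethoxyphenyl)-3,4-dimethyloxolan-2-one | COc1ccc([C@@H]2OC(=O)[C@@H](C)[C@@H]2C)cc1OC
F4 | step 4 | (3S,4S,5R)-5-(3,4-dimethoxyphenyl)-3,4-dimethyl-2-(3,4,5-trimethoxyphenyl)oxolan-2-ol | COc1ccc([C@@H]2OC(O)(c3cc(OC)c(OC)c(OC)c3)[C@@H](C)[C@@H]2C)cc1OC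
F5 | step 3 | 9-[(3S,4R)-4-(9-borabicyclo[3.3.1]nonan-9-yloxy)-4-(3,4-dimethoxyphenyl)-2,3-dimethylbutyl]-9-borabicyclo[3.3.1]nonane | COc1ccc([C@H](OB2C3CCCC2CCC3)[C@@H](C)C(C)CB2C3CCCC2CCC3)cc1OC
F6 | step 3 | 4-[(3S,4R)-4-(3,4-dimethoxyphenyl)-4-hydroxy-2,3-dimethylbutyl]-2,6-dimethoxyphenol | COc1ccc([C@H](O)[C@@H](C)C(C)Cc2cc(OC)c(O)c(OC)c2)cc1OC
F7 | step 2 | (4R)-4-benzyl-3-[(2R,3R)-3-(3,4-dimethoxyphenyl)-3-hydroxy-2-methylpropanoyl]-1,3-oxazolidin-2-one | COc1ccc([C@H](O)[C@@H](C)C(=O)N2[C@H](Cc3ccccc3)COC2=O)cc1OC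
F8 | step 2 | (2R,3R)-3-(3,4-dimethoxyphenyl)-3-hydroxy-N-methoxy-N,2-dimethylpropanamide | COc1ccc([C@H](O)[C@@H](C)C(=O)N(C)OC)cc1OC
F9 | step 2 | (3R,4R)-4-(3,4-dimethoxyphenyl)-4-hydroxy-3-methylbutan-2-one | COc1ccc([C@H](O)[C@@H](C)C(C)=O)cc1OC
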